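## Retrosynthetic overview

1. Target ⇒ silyl-protected 8-hydroxy enone: the last bonds are C-4–H (hydride), C-3–H (proton from the face away from the aryl ring) and ArO–Si cleavage.
2. 8-Hydroxy enone ⇒ 8-sulfonylhydrazone ⇒ 2,8-dione: the key disconnection is the C-8–O bond, made by O–H insertion of water into the bridging carbene (sets C-8).
3. 2,8-Dione ⇒ quinone monoketal + (E)-propenylarene: enantioselective cationic [5+2] cycloaddition (C-5–C-6 first, then C-7–C-1).
4. Quinone monoketal ⇒ allylphenol (dearomatising C–O ketalisation) ⇒ 2,3,4-trimethoxyphenol + allyl bromide; propenylarene ⇒ 5-bromo-2-methoxyphenol + propenylboronate.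
5. Ring order: the six-membered ring is the dearomatised arene; the five-membered ring, and with it the bicyclo[3.2.1]octane, closes in the [5+2] step.

Locants: bicyclo[3.2.1]octane numbering, C-1 = methoxy bridgehead, C-2 = C=O, C-3 = CH(OMe), C-4 = CH2, C-5 = allyl bridgehead, C-6 = CHMe, C-7 = CHAr, C-8 = one-carbon bridge.

The chiral acid of step 6 is used as the enantiomer that gives the configuration drawn.

## Route

Step 1
Reactants: 1 2,3,4-trimethoxyphenol; 2 allyl bromide
Product: 3 1,2,3-trimethoxy-4-(prop-2-en-1-yloxy)benzene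
Conditions: K2CO3, acetone, 56 °C
Reagents that add atoms: none
Why: Williamson ether synthesis (SN2 of the phenoxide on the allylic bromide); no stereocenter is formed.

Step 2
Reactants: 3 1,2,3-trimethoxy-4-(prop-2-en-1-yloxy)benzene
Product: 4 2,3,4-trimethoxy-6-(prop-2-en-1-yl)phenol
Conditions: N,N-diethylaniline, 200 °C
Reagents that add atoms: none
Why: Aromatic Claisen rearrangement ([3,3]-sigmatropic shift) delivers the allyl group to C-6, the only ortho position that can re-aromatise; no stereocenter is formed.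

Step 3
Reactants: 4 2,3,4-trimethoxy-6-(prop-2-en-1-yl)phenol
Product: 5 4,4,5,6-tetramethoxy-2-(prop-2-en-1-yl)cyclohexa-2,5-dien-1-one
Conditions: PhI(OAc)2, MeOH, 0 °C
Reagents that add atoms: methanol, CO
Why: Oxidative dearomatisation, in which PhI(OAc)2 oxidises the para-methoxyphenol to the phenoxonium ion and methanol forms the new C–O bond at the para carbon to give the quinone monoketal; no stereocenter is formed.

Step 4
Reactants: 6 5-bromo-2-methoxyphenol; 7 4,4,5,5-tetramethyl-2-[(1E)-prop-1-en-1-yl]-1,3,2-dioxaborolane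
Product: 8 2-methoxy-5-[(1E)-prop-1-en-1-yl]phenol
Conditions: PdCl2(dppf) (3 mol %; dppf = 1,1'-bis(diphenylphosphino)ferrocene), K2CO3, 1,4-dioxane/H2O, 80 °C
Reagents that add atoms: none
Why: Suzuki–Miyaura coupling, which transfers the alkenyl group with retention of the E geometry.

Step 5
Reactants: 8 2-methoxy-5-[(1E)-prop-1-en-1-yl]phenol
Product: 9 tert-butyl{2-methoxy-5-[(1E)-prop-1-en-1-yl]phenoxy}dimethylsilane
Conditions: TBSCl, imidazole, DMF, 23 °C
Reagents that add atoms: tert-butyldimethylsilyl chloride (TBSCl), CC(C)(C)[Si](C)(C)Cl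
Why: Silylation of the phenol, which would otherwise compete as an O- and C-nucleophile in step 6 and as an O–H insertion partner in step 8; no stereocenter is formed.

Step 6
Reactants: 5 4,4,5,6-tetramethoxy-2-(prop-2-en-1-yl)cyclohexa-2,5-dien-1-one; 9 tert-butyl{2-methoxy-5-[(1E)-prop-1-en-1-yl]phenoxy}dimethylsilane
Product: 10 (1S,5R,6R,7S)-7-{3-[(tert-butyldimethylsilyl)oxy]-4-methoxyphenyl}-1,3-dimethoxy-6-methyl-5-(prop-2-en-1-yl)bicyclo[3.2.1]oct-3-ene-2,8-dione
Conditions: 3,3'-bis(2,4,6-triisopropylphenyl)-1,1'-binaphthyl-2,2'-diyl N-(trifluoromethylsulfonyl)phosphoramidate, (ArO)2P(O)NHSO2CF3 (5 mol %; acid enantiomer chosen for (1S,5R,6R,7S)-10), CH2Cl2, −78 to −40 °C; Et3N quench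
Reagents that add atoms: none
Why: Proposed new method: the chiral acid ionises the ketal to a 4-methoxy-oxocarbenium (2-oxidopentadienyl-type) cation held in a contact ion pair, the β-carbon of the propenylarene attacks the allyl-bearing terminus on the face left open by the chiral anion (sets C-5 and C-6), the benzylic cation is then captured endo by the electron-rich dimethoxy enol ether carbon (sets C-1 and C-7, the E alkene giving 6-exo-methyl and 7-endo-aryl), and the liberated methanol removes the O-methyl group of the resulting oxocarbenium as dimethyl ether to release the 2-ketone and the proton; the closest known reactions are the racemic acid-mediated [5+2] cycloaddition of quinone monoketals with (E)-propenylarenes and chiral-anion-controlled cycloadditions of oxocarbenium ions.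

Step 7
Reactants: 10 (1S,5R,6R,7S)-7-{3-[(tert-butyldimethylsilyl)oxy]-4-methoxyphenyl}-1,3-dimethoxy-6-methyl-5-(prop-2-en-1-yl)bicyclo[3.2.1]oct-3-ene-2,8-dione
Product: 11 N'-[(1S,5R,6R,7S)-7-{3-[(tert-butyldimethylsilyl)oxy]-4-methoxyphenyl}-1,3-dimethoxy-6-methyl-2-oxo-5-(prop-2-en-1-yl)bicyclo[3.2.1]oct-3-en-8-ylidene]-2-(trifluoromethyl)benzenesulfonohydrazide
Conditions: 2-(CF3)C6H4SO2NHNH2 (1.2 equiv), AcOH (10 mol %), THF, 40 °C
Reagents that add atoms: 2-(trifluoromethyl)benzenesulfonohydrazide, NNS(=O)(=O)c1ccccc1C(F)(F)F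
Why: Hydrazone condensation (C=N bond formation) occurs at the strained, non-conjugated bridging ketone and not at the conjugated, doubly flanked C-2 carbonyl, with acid catalysis favouring dehydration over retro-Claisen cleavage; no new stereocenter is formed and the C=N geometry is immaterial.

Step 8
Reactants: 11 N'-[(1S,5R,6R,7S)-7-{3-[(tert-butyldimethylsilyl)oxy]-4-methoxyphenyl}-1,3-dimethoxy-6-methyl-2-oxo-5-(prop-2-en-1-yl)bicyclo[3.2.1]oct-3-en-8-ylidene]-2-(trifluoromethyl)benzenesulfonohydrazide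
Product: 13 (1S,5R,6R,7S,8S)-7-{3-[(tert-butyldimethylsilyl)oxy]-4-methoxyphenyl}-8-hydroxy-1,3-dimethoxy-6-methyl-5-(prop-2-en-1-yl)bicyclo[3.2.1]oct-3-en-2-one, via diazo compound 12 (not isolated)
Conditions: NaH (1.05 equiv), THF, 0 °C; then Rh2(OAc)4 (2 mol %), H2O (20 equiv), 40 °C
Reagents that add atoms: water, O
Why: Proposed new method: Bamford–Stevens loss of sulfinate gives the bridging diazoalkane, Rh2(OAc)4 turns it into a carbene that has no α-hydrogen and cannot rearrange to a bridgehead alkene, water adds to the carbene carbon from the open face over the flat enone bridge (anti to the exo-methyl on C-6) and the oxonium ylide passes its proton to the rhodium-bearing face, so that oxygen ends up syn to the enone bridge (8S), which on the same steric model is the epimer that hydride delivery to the 8-ketone would not give; the closest known reactions are metal-catalysed O–H insertions of carbenes generated from ketone N-sulfonylhydrazones (reductive etherification).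

Step 9
Reactants: 13 (1S,5R,6R,7S,8S)-7-{3-[(tert-butyldimethylsilyl)oxy]-4-methoxyphenyl}-8-hydroxy-1,3-dimethoxy-6-methyl-5-(prop-2-en-1-yl)bicyclo[3.2.1]oct-3-en-2-one
Product: 15 (1S,3S,5S,6R,7S,8S)-8-hydroxy-7-(3-hydroxy-4-methoxyphenyl)-1,3-dimethoxy-6-methyl-5-(prop-2-en-1-yl)bicyclo[3.2.1]octan-2-one, via silyl ether 14 (not isolated)
Conditions: [(Ph3P)CuH]6 (0.4 equiv), H2O (5 equiv), toluene/THF, 23 °C; then KHF2, MeOH, 23 °C
Reagents that add atoms: none
Why: Copper hydride conjugate reduction (Stryker's reagent) adds hydride to C-4 without touching the allyl group or the ketone, the copper enolate is protonated at C-3 on the face syn to C-8 (the other face is covered by the endo aryl ring and the 8-hydroxyl can relay the proton), which sets 3S, and KHF2 then cleaves the aryl silyl ether under near-neutral conditions that neither epimerise C-3 nor trigger retro-aldol opening.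

## Compound list

1 | 2,3,4-trimethoxyphenol | COc1ccc(O)c(OC)c1OC | starting material
2 | allyl bromide (3-bromoprop-1-ene) | C=CCBr | starting material
3 | 1,2,3-trimethoxy-4-(prop-2-en-1-yloxy)benzene | C=CCOc1ccc(OC)c(OC)c1OC | intermediate
4 | 2,3,4-trimethoxy-6-(prop-2-en-1-yl)phenol | C=CCc1cc(OC)c(OC)c(OC)c1O | intermediate
5 | 4,4,5,6-tetramethoxy-2-(prop-2-en-1-yl)cyclohexa-2,5-dien-1-one | C=CCC1=CC(OC)(OC)C(OC)=C(OC)C1=O | intermediate
6 | 5-bromo-2-methoxyphenol | COc1ccc(Br)cc1O | starting material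
7 | 4,4,5,5-tetramethyl-2-[(1E)-prop-1-en-1-yl]-1,3,2-dioxaborolane | C/C=C/B1OC(C)(C)C(C)(C)O1 | starting material
8 | 2-methoxy-5-[(1E)-prop-1-en-1-yl]phenol | C/C=C/c1ccc(OC)c(O)c1 | intermediate
9 | tert-butyl{2-methoxy-5-[(1E)-prop-1-en-1-yl]phenoxy}dimethylsilane | C/C=C/c1ccc(OC)c(O[Si](C)(C)C(C)(C)C)c1 | intermediate
10 | (1S,5R,6R,7S)-7-{3-[(tert-butyldimethylsilyl)oxy]-4-methoxyphenyl}-1,3-dimethoxy-6-methyl-5-(prop-2-en-1-yl)bicyclo[3.2.1]oct-3-ene-2,8-dione (7-aryl endo, 6-methyl exo) | C=CC[C@]12C=C(OC)C(=O)[C@](OC)([C@H](c3ccc(OC)c(O[Si](C)(C)C(C)(C)C)c3)[C@H]1C)C2=O | intermediate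
11 | N'-[(1S,5R,6R,7S)-7-{3-[(tert-butyldimethylsilyl)oxy]-4-methoxyphenyl}-1,3-dimethoxy-6-methyl-2-oxo-5-(prop-2-en-1-yl)bicyclo[3.2.1]oct-3-en-8-ylidene]-2-(trifluoromethyl)benzenesulfonohydrazide (C=N geometry not defined) | C=CC[C@]12C=C(OC)C(=O)[C@](OC)([C@H](c3ccc(OC)c(O[Si](C)(C)C(C)(C)C)c3)[C@H]1C)C2=NNS(=O)(=O)c1ccccc1C(F)(F)F | intermediate
12 | (1S,5R,6R,7S)-7-{3-[(tert-butyldimethylsilyl)oxy]-4-methoxyphenyl}-8-diazo-1,3-dimethoxy-6-methyl-5-(prop-2-en-1-yl)bicyclo[3.2.1]oct-3-en-2-one | C=CC[C@]12C=C(OC)C(=O)[C@](OC)([C@H](c3ccc(OC)c(O[Si](C)(C)C(C)(C)C)c3)[C@H]1C)C2=[N+]=[N-] | intermediate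
13 | (1S,5R,6R,7S,8S)-7-{3-[(tert-butyldimethylsilyl)oxy]-4-methoxyphenyl}-8-hydroxy-1,3-dimethoxy-6-methyl-5-(prop-2-en-1-yl)bicyclo[3.2.1]oct-3-en-2-one (8-OH syn to the C-2 to C-4 bridge) | C=CC[C@]12C=C(OC)C(=O)[C@](OC)([C@H](c3ccc(OC)c(O[Si](C)(C)C(C)(C)C)c3)[C@H]1C)[C@H]2O | intermediate
14 | (1S,3S,5S,6R,7S,8S)-7-{3-[(tert-butyldimethylsilyl)oxy]-4-methoxyphenyl}-8-hydroxy-1,3-dimethoxy-6-methyl-5-(prop-2-en-1-yl)bicyclo[3.2.1]octan-2-one | C=CC[C@]12C[C@H](OC)C(=O)[C@](OC)([C@H](c3ccc(OC)c(O[Si](C)(C)C(C)(C)C)c3)[C@H]1C)[C@H]2O | intermediate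
15 | (1S,3S,5S,6R,7S,8S)-8-hydroxy-7-(3-hydroxy-4-methoxyphenyl)-1,3-dimethoxy-6-methyl-5-(prop-2-en-1-yl)bicyclo[3.2.1]octan-2-one (CNP0209708.1) | C=CC[C@]12C[C@H](OC)C(=O)[C@](OC)([C@H](c3ccc(OC)c(O)c3)[C@H]1C)[C@H]2O | target

## Step count and risks

Total steps: 9. Longest linear sequence: 7 (steps 1, 2, 3, 6, 7, 8, 9).

The three steps most likely to fail:

Step 6 is a new reaction. The ee may be low, the alkene may attack the methoxy-bearing terminus of the cation, the kinetic adduct may drift to the dihydrobenzofuran, or the oxocarbenium may methylate the catalyst. The fallback uses known chemistry and sets out from 5 (with 9). The cycloaddition is run under the established achiral conditions for quinone monoketals and (E)-propenylarenes (catalytic TfOH, MeCN, −40 °C). This gives 10 as a racemate, that is, together with its mirror image (1R,5S,6S,7R)-7-{3-[(tert-butyldimethylsilyl)oxy]-4-methoxyphenyl}-1,3-dimethoxy-6-methyl-5-(prop-2-en-1-yl)bicyclo[3.2.1]oct-3-ene-2,8-dione F1. The two are separated by preparative chromatography on a chiral stationary phase, and the route is rejoined at 10.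

Step 8 is also new. The carbene may be lost to azine formation, attack on the allyl group or the enol ether, or 1,3-C–H insertion, and the face selectivity rests on a steric model that has not been tested; the C-8 configuration should be checked by NOE between H-8 and the 6-methyl group and H-7. The fallback uses known chemistry, sets out from 10 and so also bypasses step 7. NaBH4 (MeOH/CH2Cl2, −78 °C) reduces the strained bridging ketone chemoselectively. If hydride enters over the enone bridge as the model predicts, the product is the 8-epimeric alcohol (1S,5R,6R,7S,8R)-7-{3-[(tert-butyldimethylsilyl)oxy]-4-methoxyphenyl}-8-hydroxy-1,3-dimethoxy-6-methyl-5-(prop-2-en-1-yl)bicyclo[3.2.1]oct-3-en-2-one F2. Meerwein–Ponndorf–Verley/Oppenauer equilibration (Al(OiPr)3, iPrOH/acetone, toluene, 80 °C) then moves it to the more stable 8S alcohol, whose hydroxyl is clear of the exo-methyl group, and the route is rejoined at 13. If hydride instead enters from the other face, 13 is obtained directly.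

Step 9 may be slow, because the α-methoxy enone is a weak acceptor next to a quaternary carbon, and the stereochemistry at C-3 depends on kinetic protonation. The fallback separates hydride addition from protonation and sets out from 13. CuH-catalysed 1,4-hydrosilylation (Cu(OAc)2·H2O 5 mol %, 1,2-bis(diphenylphosphino)benzene, PhMe2SiH, toluene, 23 °C) gives the isolable silyl enol ether (1S,5S,6R,7S,8S)-7-{3-[(tert-butyldimethylsilyl)oxy]-4-methoxyphenyl}-2-{[dimethyl(phenyl)silyl]oxy}-1,3-dimethoxy-6-methyl-5-(prop-2-en-1-yl)bicyclo[3.2.1]oct-2-en-8-ol F3. A separate low-temperature protodesilylation with HF·pyridine (THF, −40 to 0 °C) then protonates C-3 from the exposed face and removes the aryl silyl group in the same operation, returning to the route at 15.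

## Further compounds

F1 | step 6 | (1R,5S,6S,7R)-7-{3-[(tert-butyldimethylsilyl)oxy]-4-methoxyphenyl}-1,3-dimethoxy-6-methyl-5-(prop-2-en-1-yl)bicyclo[3.2.1]oct-3-ene-2,8-dione | C=CC[C@@]12C=C(OC)C(=O)[C@@](OC)([C@@H](c3ccc(OC)c(O[Si](C)(C)C(C)(C)C)c3)[C@@H]1C)C2=O
F2 | step 8 | (1S,5R,6R,7S,8R)-7-{3-[(tert-butyldimethylsilyl)oxy]-4-methoxyphenyl}-8-hydroxy-1,3-dimethoxy-6-methyl-5-(prop-2-en-1-yl)bicyclo[3.2.1]oct-3-en-2-one | C=CC[C@]12C=C(OC)C(=O)[C@](OC)([C@H](c3ccc(OC)c(O[Si](C)(C)C(C)(C)C)c3)[C@H]1C)[C@@H]2O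
F3 | step 9 | (1S,5S,6R,7S,8S)-7-{3-[(tert-butyldimethylsilyl)oxy]-4-methoxyphenyl}-2-{[dimethyl(phenyl)silyl]oxy}-1,3-dimethoxy-6-methyl-5-(prop-2-en-1-yl)bicyclo[3.2.1]oct-2-en-8-ol | C=CC[C@]12CC(OC)=C(O[Si](C)(C)c3ccccc3)[C@](OC)([C@H](c3ccc(OC)c(O[Si](C)(C)C(C)(C)C)c3)[C@H]1C)[C@H]2O
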